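## Retrosynthetic overview

1. The last step is a double O-methylation of the 2,5-dihydroxy-1,4-benzoquinone, whose two OH groups are vinylogous carboxylic acids.
2. Key disconnection: both C(oxygen-bearing)=C(indolyl) bonds of the quinone ring are cut at once, which splits the ring into two head-to-tail three-carbon units C(indolyl)–C(=O)–C(O), i.e. two indol-3-ylpyruvates. This works because the 3,6-diaryl-2,5-dihydroxyquinone ring is the enol tautomer of a cyclohexane-1,2,4,5-tetraone: each oxygen-bearing ring carbon is a former carboxyl carbon and each indolyl-bearing ring carbon a former pyruvate CH2, so two Claisen acylations give the ring at the right oxidation level.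
3. Hetero-coupling is enforced by a temporary ring. The two pyruvates are joined as an enol ester, with the ketone of the acyl half masked as a silyl enol ether; fluoride triggers Dieckmann closure to a pyran-2,5-dione, and ethoxide contracts that lactone to the carbocycle. The tether oxygen ends up as a ring oxygen, and the quinone ring is the only ring built.
4. The hindered half comes from 7-bromoindole (C-2 reverse prenylation, C-7 Stille prenylation, C-3 alkylation with a 2-nitrosoacrylate, deoximation); the simple half from indole-3-pyruvic acid.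

Key step: step 8

Remark: the target has no stereocentre; enol-type C=C bonds of intermediates are drawn Z, but their geometry does not matter because each is consumed in the key step, and 5 and 20 each carry one transient, uncontrolled sp3 centre.

Abbreviation used in names: PInd = 2-(2-methylbut-3-en-2-yl)-7-(3-methylbut-2-en-1-yl)-1H-indol-3-yl.

## Route

Step 1
Reactants: 1 9-borabicyclo[3.3.1]nonane (9-BBN, 0.5 M in THF); 2 3-methylbuta-1,2-diene
Product: 3 9-(3-methylbut-2-en-1-yl)-9-borabicyclo[3.3.1]nonane (B-prenyl-9-BBN), used as its THF solution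
Conditions: THF, 0 °C → rt, argon
Reagents that add atoms: none
Why: Hydroboration of the allene by 9-BBN should place boron on the unsubstituted terminal carbon and hydrogen on the central carbon, the standard allene hydroboration route to B-allyl-9-BBN reagents.

Step 2
Reactants: 4 7-bromo-1H-indole; 3 B-prenyl-9-BBN
Product: 6 7-bromo-2-(2-methylbut-3-en-2-yl)-1H-indole, via chloroindolenine 5 (not isolated)
Conditions: tBuOCl, Et3N, THF, −78 °C; then 3 (THF solution), −78 °C → rt; aq. K2CO3
Reagents that add atoms: tert-butyl hypochlorite, CC(C)(C)OCl (its chlorine is carried by intermediate 5 only and leaves again as chloride)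
Why: Reverse prenylation by chloroindolenine allylboration: C-3 chlorination gives 5 (in equilibrium with its 1H-tautomer, which reacts through the same form), the C=N bond is allylborated by 3 through a six-membered chair transition state with allylic transposition so that the tertiary carbon bonds to C-2, and loss of HCl restores the indole; no competing alkene is present for the hypochlorite at this stage.

Step 3
Reactants: 6 7-bromo-2-(2-methylbut-3-en-2-yl)-1H-indole; 7 tributyl(3-methylbut-2-en-1-yl)stannane
Product: 8 2-(2-methylbut-3-en-2-yl)-7-(3-methylbut-2-en-1-yl)-1H-indole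
Conditions: Pd(PPh3)4 (5 mol %), DMF, 100 °C
Reagents that add atoms: none
Why: Stille coupling of the aryl bromide under zerovalent palladium catalysis should give the linear prenyl arene, because reductive elimination from the allylpalladium intermediate occurs at the less hindered primary terminus, and the free N–H and the vinyl group are tolerated.

Step 4
Reactants: 8 2-(2-methylbut-3-en-2-yl)-7-(3-methylbut-2-en-1-yl)-1H-indole; 9 ethyl (2Z)-3-bromo-2-(hydroxyimino)propanoate
Product: 11 ethyl (2E)-2-(hydroxyimino)-3-(PInd)propanoate, via ethyl 2-nitrosoacrylate 10 (not isolated)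
Conditions: Na2CO3, CH2Cl2, rt, slow addition of 9
Reagents that add atoms: none
Why: Na2CO3 eliminates HBr from 9 to give the nitrosoalkene 10, a strong acceptor that is attacked at its CH2 terminus by the nucleophilic indole C-3 (conjugate addition of an indole to a 2-nitrosoacrylate, a known C-3 alkylation), and tautomerisation gives the oxime; the isolated alkenes are far less nucleophilic than C-3.

Step 5
Reactants: 11 ethyl (2E)-2-(hydroxyimino)-3-(PInd)propanoate
Product: 13 ethyl 2-oxo-3-(PInd)propanoate (keto form drawn, in equilibrium with its enol), via NH ketimine 12 (not isolated)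
Conditions: TiCl3 (aq., 3 equiv), NH4OAc buffer, THF/H2O, 0 °C → rt
Reagents that add atoms: water, O
Why: Reductive deoximation: TiCl3 (trivalent titanium) cleaves the N–O bond to the NH ketimine 12, which is hydrolysed in the buffered aqueous medium to the α-keto ester under conditions mild enough to spare the acid-sensitive prenyl and 1,1-dimethylallyl groups.

Step 6
Reactants: 14 3-(1H-indol-3-yl)-2-oxopropanoic acid (indole-3-pyruvic acid)
Product: 16 (2Z)-2-[(tert-butyldimethylsilyl)oxy]-3-(1H-indol-3-yl)prop-2-enoic acid, via bis-silyl derivative 15 (not isolated)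
Conditions: TBSCl (2.5 equiv), imidazole, DMF, 0 °C → rt; then AcOH/THF/H2O (3:1:1), 0 °C
Reagents that add atoms: tert-butyldimethylsilyl chloride, CC(C)(C)[Si](C)(C)Cl
Why: The acid reacts as its Z enol and is silylated on the carboxyl and the enol oxygen, after which the far more labile silyl ester is hydrolysed selectively (standard silyl ester versus silyl ether differentiation), leaving the ketone masked and the acid free; the indole N–H is not silylated by TBSCl/imidazole.

Step 7
Reactants: 13 ethyl 2-oxo-3-(PInd)propanoate; 16 (2Z)-2-[(tert-butyldimethylsilyl)oxy]-3-(1H-indol-3-yl)prop-2-enoic acid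
Product: 17 ethyl (2Z)-2-({(2Z)-2-[(tert-butyldimethylsilyl)oxy]-3-(1H-indol-3-yl)prop-2-enoyl}oxy)-3-(PInd)prop-2-enoate
Conditions: DCC (1.2 equiv), DMAP (0.2 equiv), Et3N (1 equiv), CH2Cl2, 0 °C → rt
Reagents that add atoms: none
Why: Steglich esterification applied to an enol: the enol(ate) oxygen of 13 is acylated by the acylpyridinium derived from 16, as in the standard preparation of enol esters from enolisable keto esters and 1,3-diones, while the silyl enol ether keeps the acyl donor from self-condensing and the indole N–H groups are not acylated without strong base.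

Step 8
Reactants: 17 ethyl (2Z)-2-({(2Z)-2-[(tert-butyldimethylsilyl)oxy]-3-(1H-indol-3-yl)prop-2-enoyl}oxy)-3-(PInd)prop-2-enoate
Product: 21 2,5-dihydroxy-3-(1H-indol-3-yl)-6-(PInd)cyclohexa-2,5-diene-1,4-dione, via free enolate 18 (not isolated), via pyrandione lactone 19 (not isolated), via seco keto ester 20 (not isolated)
Conditions: TBAF (1.1 equiv, anhydrous), THF, −78 → 0 °C; then NaOEt (4 equiv), EtOH, 0 → 60 °C, argon; cold 0.5 M HCl
Reagents that add atoms: none
Why: Proposed new method: fluoride removes the silyl mask and frees the enolate 18 of the indolylpyruvoyl unit, whose carbon attacks the neighbouring ethyl ester carbonyl in a 6-(enolendo)-exo-trig Dieckmann closure (the six-ring homologue of the Lacey–Dieckmann tetronic acid synthesis), giving pyran-2,5-dione 19 and the first new C–C bond, between the carbon that carries the plain indole and a carbon that becomes oxygen-bearing. Ethoxide (the one just expelled, supplemented by NaOEt of the same constitution) then opens the enol-lactone carbonyl of 19 to the keto ester enolate 20, and the freed enolate carbon that carries the PInd group closes onto that ester in a second 6-(enolendo)-exo-trig Claisen step, which forms the second C–C bond and the carbocycle; the closest known reaction is the alkoxide-driven enol-lactone to cyclic 1,3-diketone rearrangement that converts benzylidenephthalide into 2-phenylindane-1,3-dione. The resulting 3,6-diarylcyclohexane-1,2,4,5-tetraone is the keto tautomer of the 2,5-dihydroxy-1,4-benzoquinone, so no redox step is needed, and formation of its doubly vinylogous carboxylate dianion should be the thermodynamic sink that pulls the reversible acyl transfers forward. The step needs hetero- over homo-coupling and Claisen over aldol reactivity: the enol-ester tether should secure the first because the first C–C bond is made intramolecularly before any alkoxide is added, and the second because both ketone carbonyls are held as enol ester or enolate, leaving only ester carbonyls electrophilic. The 2-tert-alkyl group twists the acrylate out of the indole plane, which should keep the ester that is attacked first electrophilic; no stereocentre is formed.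

Step 9
Reactants: 21 2,5-dihydroxy-3-(1H-indol-3-yl)-6-(PInd)cyclohexa-2,5-diene-1,4-dione
Product: 22 2,5-dimethoxy-3-(1H-indol-3-yl)-6-(PInd)cyclohexa-2,5-diene-1,4-dione (target, CNP0163342.0)
Conditions: TMSCHN2 (2 M in hexanes, 3 equiv), MeOH/toluene (1:4), 0 °C → rt
Reagents that add atoms: (trimethylsilyl)diazomethane, C[Si](C)(C)C=[N+]=[N-]
Why: The two hydroxyl groups are vinylogous carboxylic acids and should be esterified like acids by trimethylsilyldiazomethane in methanol to the 2,5-dimethoxy-1,4-benzoquinone, while the far less acidic indole N–H groups do not react; O-methylation of dihydroxyquinones of this type is known chemistry, and both tautomers of 21 lead to the same dimethyl ether.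

## Compound list

1 | 9-borabicyclo[3.3.1]nonane (9-BBN) | [BH]1C2CCCC1CCC2 | starting material
2 | 3-methylbuta-1,2-diene | C=C=C(C)C | starting material
3 | 9-(3-methylbut-2-en-1-yl)-9-borabicyclo[3.3.1]nonane | CC(C)=CCB1C2CCCC1CCC2 | intermediate
4 | 7-bromo-1H-indole | Brc1cccc2cc[nH]c12 | starting material
5 | 7-bromo-3-chloro-3H-indole (racemic chloroindolenine, not isolated) | ClC1C=Nc2c(Br)cccc12 | intermediate
6 | 7-bromo-2-(2-methylbut-3-en-2-yl)-1H-indole | C=CC(C)(C)c1cc2cccc(Br)c2[nH]1 | intermediate
7 | tributyl(3-methylbut-2-en-1-yl)stannane | CCCC[Sn](CCCC)(CCCC)CC=C(C)C | starting material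
8 | 2-(2-methylbut-3-en-2-yl)-7-(3-methylbut-2-en-1-yl)-1H-indole | C=CC(C)(C)c1cc2cccc(CC=C(C)C)c2[nH]1 | intermediate
9 | ethyl (2Z)-3-bromo-2-(hydroxyimino)propanoate | CCOC(=O)/C(CBr)=N/O | starting material
10 | ethyl 2-nitrosoprop-2-enoate (not isolated) | CCOC(=O)C(=C)N=O | intermediate
11 | ethyl (2E)-2-(hydroxyimino)-3-(PInd)propanoate | CCOC(=O)/C(Cc1c(C(C)(C)C=C)[nH]c2c(CC=C(C)C)cccc12)=N/O | intermediate
12 | ethyl 2-imino-3-(PInd)propanoate (NH ketimine, not isolated) | CCOC(=O)C(=N)Cc1c(C(C)(C)C=C)[nH]c2c(CC=C(C)C)cccc12 | intermediate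
13 | ethyl 2-oxo-3-(PInd)propanoate | CCOC(=O)C(=O)Cc1c(C(C)(C)C=C)[nH]c2c(CC=C(C)C)cccc12 | intermediate
14 | 3-(1H-indol-3-yl)-2-oxopropanoic acid (indole-3-pyruvic acid) | OC(=O)C(=O)Cc1c[nH]c2ccccc12 | starting material
15 | tert-butyldimethylsilyl (2Z)-2-[(tert-butyldimethylsilyl)oxy]-3-(1H-indol-3-yl)prop-2-enoate (not isolated) | CC(C)(C)[Si](C)(C)OC(=O)/C(O[Si](C)(C)C(C)(C)C)=C/c1c[nH]c2ccccc12 | intermediate
16 | (2Z)-2-[(tert-butyldimethylsilyl)oxy]-3-(1H-indol-3-yl)prop-2-enoic acid | OC(=O)/C(O[Si](C)(C)C(C)(C)C)=C/c1c[nH]c2ccccc12 | intermediate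
17 | ethyl (2Z)-2-({(2Z)-2-[(tert-butyldimethylsilyl)oxy]-3-(1H-indol-3-yl)prop-2-enoyl}oxy)-3-(PInd)prop-2-enoate | CCOC(=O)/C(OC(=O)/C(O[Si](C)(C)C(C)(C)C)=C/c1c[nH]c2ccccc12)=C/c1c(C(C)(C)C=C)[nH]c2c(CC=C(C)C)cccc12 | intermediate
18 | ethyl (2Z)-2-{[3-(1H-indol-3-yl)-2-oxopropanoyl]oxy}-3-(PInd)prop-2-enoate (desilylated enolate, drawn as neutral keto form, not isolated) | CCOC(=O)/C(OC(=O)C(=O)Cc1c[nH]c2ccccc12)=C/c1c(C(C)(C)C=C)[nH]c2c(CC=C(C)C)cccc12 | intermediate
19 | (6Z)-3-hydroxy-4-(1H-indol-3-yl)-6-[(PInd)methylidene]-2H-pyran-2,5(6H)-dione (not isolated) | O=C1O/C(=C\c2c(C(C)(C)C=C)[nH]c3c(CC=C(C)C)cccc23)C(=O)C(c2c[nH]c3ccccc23)=C1O | intermediate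
20 | ethyl 3-(1H-indol-3-yl)-2,4,5-trioxo-6-(PInd)hexanoate (triketo form drawn, C-3 enolised, not isolated) | CCOC(=O)C(=O)C(c1c[nH]c2ccccc12)C(=O)C(=O)Cc1c(C(C)(C)C=C)[nH]c2c(CC=C(C)C)cccc12 | intermediate
21 | 2,5-dihydroxy-3-(1H-indol-3-yl)-6-(PInd)cyclohexa-2,5-diene-1,4-dione | C=CC(C)(C)c1[nH]c2c(CC=C(C)C)cccc2c1C1=C(O)C(=O)C(c2c[nH]c3ccccc23)=C(O)C1=O | intermediate
22 | 2,5-dimethoxy-3-(1H-indol-3-yl)-6-(PInd)cyclohexa-2,5-diene-1,4-dione | C=CC(C)(C)c1[nH]c2c(CC=C(C)C)cccc2c1C1=C(OC)C(=O)C(c2c[nH]c3ccccc23)=C(OC)C1=O | target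

## Step count and risks

Total step count: 9.
Longest linear sequence: 8 steps (steps 1, 2, 3, 4, 5, 7, 8, 9); 7 steps counted from 7-bromoindole.

Steps most likely to fail:

1. Step 8 (proposed new method). The cascade could stall at the pyrandione stage. Retro-Claisen cleavage followed by alcoholysis of the enol ester could also release the two pyruvates, which would then scramble to homo-coupled quinones or aldol-derived lactones. The fallback buys the quinone core instead of building it, sets out from 8 and uses only established indole–haloquinone chemistry. Indole is added to 2,5-dichloro-1,4-benzoquinone under acid catalysis (cat. HCl, THF, rt) to give the mono(indolyl)hydroquinone F1, which DDQ oxidises to the mono(indolyl)dichloroquinone F2. Compound 8 is then added to the only free position of F2 in AcOH (rt to 50 °C, the weak acid sparing the 1,1-dimethylallyl group) to give the bis(indolyl)hydroquinone F3, which DDQ oxidises to the bis(indolyl)dichloroquinone F4. NaOH in MeOH at reflux replaces both chlorides by oxygen and, after acidification, gives 21, where the route is rejoined for step 9. Compounds 9 to 20 are then not needed.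

2. Step 7. The hindered, largely ketonic 13 may enolise poorly and be acylated slowly or on carbon, and the activated acid 16 may lose its silyl group or self-condense. The fallback exchanges the roles of the two halves, so that the unhindered, fully enolic partner is the one acylated. Setting out from 13, TBSOTf/Et3N (CH2Cl2, −78 °C) should give the hindered silyl enol ether ester F5, and Me3SnOH (1,2-dichloroethane, 70 °C) the hindered silyloxyacrylic acid F6. Acid 14 is esterified (EtI, KHCO3, DMF) to ethyl indol-3-ylpyruvate F7, and DCC/DMAP coupling of F6 with the enol of F7 gives the role-reversed enol ester F8. Under the conditions of step 8, F8 should pass through the role-reversed free enolate F9, the role-reversed pyrandione F10 and the role-reversed seco keto ester F11, making the same two ring bonds in the opposite order, and come back to the route at 21.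

3. Step 5. TiCl3 may over-reduce the α-keto ester, the enamine tautomer of 12 may hydrolyse slowly, and the prenyl groups may cyclise under acid. The fallback builds the pyruvate by olefination instead of via the oxime and sets out from 8. Vilsmeier–Haack formylation (POCl3, DMF, 0 °C → rt; aq. NaOH) should give the hindered indole-3-carbaldehyde F12. Horner–Wadsworth–Emmons olefination with ethyl 2-[(tert-butyldimethylsilyl)oxy]-2-(diethoxyphosphoryl)acetate (LiN(SiMe3)2, 2.2 equiv, THF, −78 °C → rt) gives the hindered silyl enol ether ester F5, the compound already described under the fallback for step 7. Buffered desilylation (TBAF/AcOH, THF, 0 °C) returns to the route at 13; compounds 9 to 12 are then not needed.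

## Further compounds

F1 | step 8 | mono(indolyl)hydroquinone: 2,5-dichloro-3-(1H-indol-3-yl)benzene-1,4-diol | Oc1cc(Cl)c(O)c(-c2c[nH]c3ccccc23)c1Cl
F2 | step 8 | mono(indolyl)dichloroquinone: 2,5-dichloro-3-(1H-indol-3-yl)cyclohexa-2,5-diene-1,4-dione | O=C1C=C(Cl)C(=O)C(c2c[nH]c3ccccc23)=C1Cl
F3 | step 8 | bis(indolyl)hydroquinone: 2,5-dichloro-3-(1H-indol-3-yl)-6-(PInd)benzene-1,4-diol | Oc1c(Cl)c(-c2c[nH]c3ccccc23)c(O)c(Cl)c1-c1c(C(C)(C)C=C)[nH]c2c(CC=C(C)C)cccc12
F4 | step 8 | bis(indolyl)dichloroquinone: 2,5-dichloro-3-(1H-indol-3-yl)-6-(PInd)cyclohexa-2,5-diene-1,4-dione | O=C1C(Cl)=C(c2c[nH]c3ccccc23)C(=O)C(Cl)=C1c1c(C(C)(C)C=C)[nH]c2c(CC=C(C)C)cccc12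
F5 | step 7 | hindered silyl enol ether ester: ethyl (2Z)-2-[(tert-butyldimethylsilyl)oxy]-3-(PInd)prop-2-enoate | CCOC(=O)/C(O[Si](C)(C)C(C)(C)C)=C/c1c(C(C)(C)C=C)[nH]c2c(CC=C(C)C)cccc12
F6 | step 7 | hindered silyloxyacrylic acid: (2Z)-2-[(tert-butyldimethylsilyl)oxy]-3-(PInd)prop-2-enoic acid | OC(=O)/C(O[Si](C)(C)C(C)(C)C)=C/c1c(C(C)(C)C=C)[nH]c2c(CC=C(C)C)cccc12
F7 | step 7 | ethyl indol-3-ylpyruvate: ethyl 3-(1H-indol-3-yl)-2-oxopropanoate | CCOC(=O)C(=O)Cc1c[nH]c2ccccc12
F8 | step 7 | role-reversed enol ester: ethyl (2Z)-2-({(2Z)-2-[(tert-butyldimethylsilyl)oxy]-3-(PInd)prop-2-enoyl}oxy)-3-(1H-indol-3-yl)prop-2-enoate | CCOC(=O)/C(OC(=O)/C(O[Si](C)(C)C(C)(C)C)=C/c1c(C(C)(C)C=C)[nH]c2c(CC=C(C)C)cccc12)=C/c1c[nH]c2ccccc12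
F9 | step 7 | role-reversed free enolate (neutral keto form): ethyl (2Z)-3-(1H-indol-3-yl)-2-{[2-oxo-3-(PInd)propanoyl]oxy}prop-2-enoate | CCOC(=O)/C(OC(=O)C(=O)Cc1c(C(C)(C)C=C)[nH]c2c(CC=C(C)C)cccc12)=C/c1c[nH]c2ccccc12
F10 | step 7 | role-reversed pyrandione: (6Z)-3-hydroxy-6-[(1H-indol-3-yl)methylidene]-4-(PInd)-2H-pyran-2,5(6H)-dione | O=C1O/C(=C\c2c[nH]c3ccccc23)C(=O)C(c2c(C(C)(C)C=C)[nH]c3c(CC=C(C)C)cccc23)=C1O
F11 | step 7 | role-reversed seco keto ester: ethyl 6-(1H-indol-3-yl)-2,4,5-trioxo-3-(PInd)hexanoate | CCOC(=O)C(=O)C(c1c(C(C)(C)C=C)[nH]c2c(CC=C(C)C)cccc12)C(=O)C(=O)Cc1c[nH]c2ccccc12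
F12 | step 5 | hindered indole-3-carbaldehyde: 2-(2-methylbut-3-en-2-yl)-7-(3-methylbut-2-en-1-yl)-1H-indole-3-carbaldehyde | O=Cc1c(C(C)(C)C=C)[nH]c2c(CC=C(C)C)cccc12
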